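## Retrosynthetic overview
1. The target comes from one final hydrogenation that removes four O-benzyl groups and saturates an enone C=C. The acetate is put on beforehand, at the only phenol that was masked differently (as a MOM ether).
2. Key C–C bond, C2–C3 of the tether: a crossed aldol addition of the lithium enolate of 2,4,6-tris(benzyloxy)acetophenone (ring A) to a 9-arylnonanal (ring B), followed by dehydration.
3. The 9-arylnonanal comes from 2-(benzyloxy)-6-(methoxymethoxy)benzaldehyde by Wittig reaction with a C8 hydroxyalkyl ylide, diimide saturation and alcohol oxidation.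
4. Ring B is desymmetrised without a statistical step: resorcinol, bis-MOM ether, ortho-lithiation and formylation, carbonyl-assisted mono-MOM cleavage, then benzylation.
5. No ring is formed. Both benzene rings are bought, as phloroacetophenone and resorcinol.

Assumption: the SMILES has no stereocentre and no stereogenic double bond, so the target is achiral and no enantiomer has to be selected. The tether is read as ten CH2 groups plus the ketone carbon.

## Route

Step 1
Reactants: 1 1-(2,4,6-trihydroxyphenyl)ethanone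
Product: 2 1-[2,4,6-tris(benzyloxy)phenyl]ethanone
Conditions: BnBr (3.6 equiv), K2CO3 (5 equiv), DMF, 80 °C
Reagents that add atoms: benzyl bromide, BrCc1ccccc1
Why: Williamson ether synthesis; K2CO3 in hot DMF ionises all three phenols, including the two hydrogen-bonded ones, and leaves a base-stable ketone whose only acidic site is the CH3 group.

Step 2
Reactants: 3 resorcinol
Product: 4 1,3-bis(methoxymethoxy)benzene
Conditions: MOMCl (2.5 equiv), iPr2NEt (3 equiv), CH2Cl2, 0 °C to rt
Reagents that add atoms: chloromethyl methyl ether, COCCl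
Why: O-alkylation of both phenols (MOM protection) installs two base-stable acetals that also serve as directing groups for step 3.

Step 3
Reactants: 4 1,3-bis(methoxymethoxy)benzene
Product: 6 2,6-bis(methoxymethoxy)benzaldehyde, via 2-lithio-1,3-bis(methoxymethoxy)benzene 5 (not isolated)
Conditions: n-BuLi (1.1 equiv), TMEDA, THF, −10 to 0 °C; then DMF, 0 °C to rt; aq NH4Cl
Reagents that add atoms: N,N-dimethylformamide, CN(C)C=O (gives the CHO group); n-butyllithium, [Li]CCCC (its lithium sits only in intermediate 5)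
Why: Directed ortho-metalation; the two MOM groups cooperatively steer lithiation to the shared C2 position, and DMF formylates the aryllithium.

Step 4
Reactants: 6 2,6-bis(methoxymethoxy)benzaldehyde
Product: 7 2-hydroxy-6-(methoxymethoxy)benzaldehyde
Conditions: conc. HCl (ca. 2 equiv), THF, rt, about 1.5 h, stopped by TLC control
Reagents that add atoms: none
Why: Acid-catalysed acetal hydrolysis; the freed OH locks the aldehyde in a strong hydrogen bond, so the second MOM group cleaves much more slowly and the reaction can be stopped at the mono-phenol.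

Step 5
Reactants: 7 2-hydroxy-6-(methoxymethoxy)benzaldehyde
Product: 8 2-(benzyloxy)-6-(methoxymethoxy)benzaldehyde
Conditions: BnBr (1.2 equiv), K2CO3 (2 equiv), DMF, 50 °C
Reagents that add atoms: benzyl bromide, BrCc1ccccc1
Why: Williamson ether synthesis on the single free phenol gives ring B with two orthogonal masks, Bn (hydrogenolysis) and MOM (acid).

Step 6
Reactants: 9 octane-1,8-diol
Product: 10 8-bromooctan-1-ol
Conditions: 48% aq HBr (1.2 equiv), toluene, reflux
Reagents that add atoms: hydrogen bromide, Br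
Why: SN2 monobromination in a two-phase system; the bromo alcohol passes into the toluene layer, away from the acid, which suppresses dibromide formation.

Step 7
Reactants: 10 8-bromooctan-1-ol
Product: 11 (8-hydroxyoctyl)triphenylphosphonium bromide
Conditions: PPh3 (1.05 equiv), MeCN, reflux
Reagents that add atoms: triphenylphosphine, c1ccc(cc1)P(c1ccccc1)c1ccccc1
Why: SN2 quaternisation of PPh3 by an unhindered primary bromide; the free alcohol does not interfere.

Step 8
Reactants: 11 (8-hydroxyoctyl)triphenylphosphonium bromide; 8 2-(benzyloxy)-6-(methoxymethoxy)benzaldehyde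
Product: 13 (Z)-9-[2-(benzyloxy)-6-(methoxymethoxy)phenyl]non-8-en-1-ol, via sodium alkoxide ylide 12 (not isolated)
Conditions: 11 (1.3 equiv), NaN(SiMe3)2 (2.6 equiv), THF, −78 to 0 °C; then 8, −78 °C to rt; aq NH4Cl
Reagents that add atoms: NaN(SiMe3)2, C[Si](C)(C)[N-][Si](C)(C)C.[Na+] (its sodium sits only in intermediate 12)
Why: Wittig olefination; two equivalents of base give the alkoxide ylide, which adds to the non-enolisable aldehyde, and the mainly Z geometry (with some E) does not matter because step 9 saturates the alkene.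

Step 9
Reactants: 13 (Z)-9-[2-(benzyloxy)-6-(methoxymethoxy)phenyl]non-8-en-1-ol
Product: 14 9-[2-(benzyloxy)-6-(methoxymethoxy)phenyl]nonan-1-ol
Conditions: TsNHNH2 (8 equiv), NaOAc (8 equiv), DME/H2O, reflux
Reagents that add atoms: none
Why: Diimide reduction; concerted syn transfer of H2 to the non-polar C=C cannot hydrogenolyse the aryl benzyl ether, and removing the electron-rich styrene here protects it from the acid of step 13.

Step 10
Reactants: 14 9-[2-(benzyloxy)-6-(methoxymethoxy)phenyl]nonan-1-ol
Product: 15 9-[2-(benzyloxy)-6-(methoxymethoxy)phenyl]nonanal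
Conditions: TEMPO (10 mol %), PhI(OAc)2 (1.1 equiv), CH2Cl2, rt
Reagents that add atoms: none
Why: TEMPO (oxoammonium) oxidation under anhydrous conditions stops cleanly at the aldehyde and leaves the aryl ethers and the MOM acetal untouched.

Step 11
Reactants: 2 1-[2,4,6-tris(benzyloxy)phenyl]ethanone; 15 9-[2-(benzyloxy)-6-(methoxymethoxy)phenyl]nonanal
Product: 17 (±)-11-[2-(benzyloxy)-6-(methoxymethoxy)phenyl]-3-hydroxy-1-[2,4,6-tris(benzyloxy)phenyl]undecan-1-one, via lithium enolate 16 (not isolated)
Conditions: 2 (1.1 equiv), LiN(iPr)2 (1.1 equiv), THF, −78 °C, 45 min; then 15 (1.0 equiv), −78 °C, 1 h; aq NH4Cl at −78 °C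
Reagents that add atoms: LiN(iPr)2, CC(C)[N-]C(C)C.[Li+] (its lithium sits only in intermediate 16)
Why: Directed crossed aldol addition; the ketone is fully converted to its only possible enolate before the enolisable aldehyde is added, so addition outruns proton transfer at −78 °C, and the new C3 carbinol centre forms racemic and is erased in step 12.

Step 12
Reactants: 17 (±)-11-[2-(benzyloxy)-6-(methoxymethoxy)phenyl]-3-hydroxy-1-[2,4,6-tris(benzyloxy)phenyl]undecan-1-one
Product: 19 (E)-11-[2-(benzyloxy)-6-(methoxymethoxy)phenyl]-1-[2,4,6-tris(benzyloxy)phenyl]undec-2-en-1-one, via C3 mesylate 18 (not isolated)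
Conditions: MsCl (1.5 equiv), Et3N (4 equiv), CH2Cl2, 0 °C to rt
Reagents that add atoms: methanesulfonyl chloride, CS(=O)(=O)Cl (its CH3SO2 group sits only in intermediate 18)
Why: Mesylation followed by E1cB elimination completes the aldol condensation under non-acidic conditions and gives the more stable E enone.

Step 13
Reactants: 19 (E)-11-[2-(benzyloxy)-6-(methoxymethoxy)phenyl]-1-[2,4,6-tris(benzyloxy)phenyl]undec-2-en-1-one
Product: 20 (E)-11-[2-(benzyloxy)-6-hydroxyphenyl]-1-[2,4,6-tris(benzyloxy)phenyl]undec-2-en-1-one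
Conditions: 6 M aq HCl/THF (1:5), 45 °C
Reagents that add atoms: none
Why: Acid hydrolysis of the aryl MOM acetal; benzyl ethers and the enone tolerate dilute HCl, no alcohol co-solvent is present to add to the enone, and ring A has no free OH that could close a chromanone.

Step 14
Reactants: 20 (E)-11-[2-(benzyloxy)-6-hydroxyphenyl]-1-[2,4,6-tris(benzyloxy)phenyl]undec-2-en-1-one
Product: 21 3-(benzyloxy)-2-{(E)-11-oxo-11-[2,4,6-tris(benzyloxy)phenyl]undec-9-en-1-yl}phenyl acetate
Conditions: Ac2O (1.5 equiv), pyridine (3 equiv), CH2Cl2, 0 °C to rt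
Reagents that add atoms: acetic anhydride, CC(=O)OC(C)=O
Why: O-acetylation (nucleophilic acyl substitution) of the only free hydroxyl in the molecule places the acetate without ambiguity.

Step 15
Reactants: 21 3-(benzyloxy)-2-{(E)-11-oxo-11-[2,4,6-tris(benzyloxy)phenyl]undec-9-en-1-yl}phenyl acetate
Product: 22 3-hydroxy-2-[11-oxo-11-(2,4,6-trihydroxyphenyl)undecyl]phenyl acetate
Conditions: H2 (1 atm), 10% Pd/C, EtOAc, rt, stopped after uptake of 5 equiv H2
Reagents that add atoms: none
Why: Catalytic hydrogenation and hydrogenolysis; the enone C=C is saturated quickly and the four benzyl ethers are cleaved under neutral, alcohol-free conditions that spare the aryl acetate and the hydrogen-bonded acylphloroglucinol ketone.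

## Compound list
1 | 1-(2,4,6-trihydroxyphenyl)ethanone (phloroacetophenone) | CC(=O)c1c(O)cc(O)cc1O | starting material
2 | 1-[2,4,6-tris(benzyloxy)phenyl]ethanone | CC(=O)c1c(OCc2ccccc2)cc(OCc2ccccc2)cc1OCc1ccccc1 | intermediate
3 | resorcinol (benzene-1,3-diol) | Oc1cccc(O)c1 | starting material
4 | 1,3-bis(methoxymethoxy)benzene | COCOc1cccc(OCOC)c1 | intermediate
5 | 2-lithio-1,3-bis(methoxymethoxy)benzene | [Li]c1c(OCOC)cccc1OCOC | intermediate
6 | 2,6-bis(methoxymethoxy)benzaldehyde | COCOc1cccc(OCOC)c1C=O | intermediate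
7 | 2-hydroxy-6-(methoxymethoxy)benzaldehyde | COCOc1cccc(O)c1C=O | intermediate
8 | 2-(benzyloxy)-6-(methoxymethoxy)benzaldehyde | COCOc1cccc(OCc2ccccc2)c1C=O | intermediate
9 | octane-1,8-diol | OCCCCCCCCO | starting material
10 | 8-bromooctan-1-ol | OCCCCCCCCBr | intermediate
11 | (8-hydroxyoctyl)triphenylphosphonium bromide | [Br-].OCCCCCCCC[P+](c1ccccc1)(c1ccccc1)c1ccccc1 | intermediate
12 | sodium 8-(triphenylphosphoranylidene)octan-1-olate | [Na+].[O-]CCCCCCCC=P(c1ccccc1)(c1ccccc1)c1ccccc1 | intermediate
13 | (Z)-9-[2-(benzyloxy)-6-(methoxymethoxy)phenyl]non-8-en-1-ol | OCCCCCCC/C=C\c1c(OCOC)cccc1OCc1ccccc1 | intermediate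
14 | 9-[2-(benzyloxy)-6-(methoxymethoxy)phenyl]nonan-1-ol | OCCCCCCCCCc1c(OCOC)cccc1OCc1ccccc1 | intermediate
15 | 9-[2-(benzyloxy)-6-(methoxymethoxy)phenyl]nonanal | O=CCCCCCCCCc1c(OCOC)cccc1OCc1ccccc1 | intermediate
16 | lithium 1-[2,4,6-tris(benzyloxy)phenyl]ethen-1-olate | [Li]OC(=C)c1c(OCc2ccccc2)cc(OCc2ccccc2)cc1OCc1ccccc1 | intermediate
17 | (±)-11-[2-(benzyloxy)-6-(methoxymethoxy)phenyl]-3-hydroxy-1-[2,4,6-tris(benzyloxy)phenyl]undecan-1-one (racemic) | O=C(CC(O)CCCCCCCCc1c(OCOC)cccc1OCc1ccccc1)c1c(OCc2ccccc2)cc(OCc2ccccc2)cc1OCc1ccccc1 | intermediate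
18 | (±)-11-[2-(benzyloxy)-6-(methoxymethoxy)phenyl]-1-oxo-1-[2,4,6-tris(benzyloxy)phenyl]undecan-3-yl methanesulfonate (racemic) | O=C(CC(OS(C)(=O)=O)CCCCCCCCc1c(OCOC)cccc1OCc1ccccc1)c1c(OCc2ccccc2)cc(OCc2ccccc2)cc1OCc1ccccc1 | intermediate
19 | (E)-11-[2-(benzyloxy)-6-(methoxymethoxy)phenyl]-1-[2,4,6-tris(benzyloxy)phenyl]undec-2-en-1-one | O=C(/C=C/CCCCCCCCc1c(OCOC)cccc1OCc1ccccc1)c1c(OCc2ccccc2)cc(OCc2ccccc2)cc1OCc1ccccc1 | intermediate
20 | (E)-11-[2-(benzyloxy)-6-hydroxyphenyl]-1-[2,4,6-tris(benzyloxy)phenyl]undec-2-en-1-one | O=C(/C=C/CCCCCCCCc1c(O)cccc1OCc1ccccc1)c1c(OCc2ccccc2)cc(OCc2ccccc2)cc1OCc1ccccc1 | intermediate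
21 | 3-(benzyloxy)-2-{(E)-11-oxo-11-[2,4,6-tris(benzyloxy)phenyl]undec-9-en-1-yl}phenyl acetate | O=C(/C=C/CCCCCCCCc1c(OC(C)=O)cccc1OCc1ccccc1)c1c(OCc2ccccc2)cc(OCc2ccccc2)cc1OCc1ccccc1 | intermediate
22 | 3-hydroxy-2-[11-oxo-11-(2,4,6-trihydroxyphenyl)undecyl]phenyl acetate (achiral) | CC(=O)Oc1cccc(O)c1CCCCCCCCCCC(=O)c1c(O)cc(O)cc1O | target

## Summary
Total step count: 15.
Longest linear sequence: 12 steps, from resorcinol 3 through steps 2, 3, 4, 5, 8, 9, 10, 11, 12, 13, 14 and 15.

Three steps most likely to fail: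

**Step 11 (crossed aldol).** The risks are proton transfer from the enolisable aldehyde to the basic enolate, and retro-aldol if the mixture warms before the quench. The fallback sets out from 2 and comes back at 17.
- Ketone 2 is treated with Me3SiOTf and Et3N in CH2Cl2 at 0 °C and isolated as trimethyl({1-[2,4,6-tris(benzyloxy)phenyl]ethenyl}oxy)silane F1.
- This neutral nucleophile is added to aldehyde 15, activated by BF3·OEt2 in CH2Cl2 at −78 °C (Mukaiyama aldol). No strong base ever meets the aldehyde.
- Work-up with aqueous NaHCO3 delivers 17.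

**Step 15 (global hydrogenation).** The risks are early loss of an ortho benzyl group, after which the free OH adds to the enone to give a chromanone, over-reduction of the aryl ketone, and stalled debenzylation. The fallback sets out from 21 and comes back at 22. It separates the two events.
- Conjugate reduction of 21 with [(Ph3P)CuH]6 in wet toluene at rt gives 3-(benzyloxy)-2-{11-oxo-11-[2,4,6-tris(benzyloxy)phenyl]undecyl}phenyl acetate F2.
- The four benzyl ethers are then removed without hydrogen, using BCl3 and pentamethylbenzene as cation scavenger in CH2Cl2 at −78 °C. This leaves the ketone and the acetate alone and gives 22.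

**Step 9 (diimide reduction).** The risk is incomplete conversion of the hindered, ortho,ortho-disubstituted styrene. The fallback sets out from 13 and comes back at 14.
- Full hydrogenation of 13 (H2, 10% Pd/C, EtOAc, rt) knowingly sacrifices the benzyl ether and gives 2-(9-hydroxynonyl)-3-(methoxymethoxy)phenol F3.
- The phenol is re-benzylated with BnBr and K2CO3 in DMF at 50 °C, conditions under which the primary alcohol stays untouched, to give 14.

## Further compounds
F1 | step 11 | trimethyl({1-[2,4,6-tris(benzyloxy)phenyl]ethenyl}oxy)silane | C=C(O[Si](C)(C)C)c1c(OCc2ccccc2)cc(OCc2ccccc2)cc1OCc1ccccc1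
F2 | step 15 | 3-(benzyloxy)-2-{11-oxo-11-[2,4,6-tris(benzyloxy)phenyl]undecyl}phenyl acetate | CC(=O)Oc1cccc(OCc2ccccc2)c1CCCCCCCCCCC(=O)c1c(OCc2ccccc2)cc(OCc2ccccc2)cc1OCc1ccccc1
F3 | step 9 | 2-(9-hydroxynonyl)-3-(methoxymethoxy)phenol | OCCCCCCCCCc1c(O)cccc1OCOC
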